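# Synthesis proposal for CNP0270206.1: flavone annulation by aryne insertion into an arylpropiolic acid

Locants used throughout: the cyclohexene is C1''–C6'' (C1'' bears the methyl group, C1''=C2'' is the ring alkene, C3'' bears the flavone, C4'' the aroyl group, C5'' the 2,4-dihydroxyphenyl group, C6'' is CH2). The flavone has its usual numbering (O1, C2, C3, C4, C4a, C5–C8, C8a). MOM = methoxymethyl.

## Analysis of the target

Target 29 is a mulberry-type Diels–Alder adduct. A 1''-methylcyclohex-1''-ene carries on three contiguous sp3 carbons a flavone bonded through its C6 (at C3''), a 2,4-dihydroxy-3-prenylbenzoyl group (at C4'') and a 2,4-dihydroxyphenyl group (at C5''). The flavone is 5,7-dihydroxy-2-(2,4-dihydroxyphenyl)chromen-4-one, so ring A is a phloroglucinol ring whose C6, between the 5- and 7-oxygens, is joined to C3''. The stereotriad is (3''S,4''R,5''S): the C3'' aryl and C4'' aroyl groups are cis, the aroyl and C5'' aryl groups are trans, which is the pattern of an endo adduct of an E-chalcone. Sensitive points are eight free phenols, a prenyl group and a trisubstituted ring alkene that acid can cyclise onto neighbouring phenols, a C4''–H that is alpha to the ketone and can epimerise, and a ketone flanked by phenols that can ketalise. The synthesis is hard because the triad must be made as one enantiomer, the aryl–C3'' bond sits between two oxygens, and the pyranone must be fused to the phloroglucinol ring so that the cyclohexenyl group ends at C6 and not at C8. The strategy rests on one feature of ring A: C8a (bearing O1) and C4a (bearing the C4 carbonyl) are neighbours, with hydrogen at C8 and oxygen at C5. That is the substitution pattern left when a 3-alkoxyaryne spanning C4a and C8a takes up an oxygen nucleophile at C8a and an acyl group at C4a.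

## Retrosynthetic reasoning

**29 to 28.** All eight phenols are carried as MOM ethers, so the last operation is a single acidic acetal cleavage of 28. One protecting group type keeps the aryne step free of acidic O–H groups and leaves only one deprotection event.

**28 to 26.** The O1–C2 bond is cut, which leads back to ynone 26. In 26 the only free phenol is the one on C8a, so 6-endo oxa-Michael closure can give only one flavone. A secondary amine is planned as promoter, acting through enaminone 27, because this mode is known to favour the six-membered ring over the aurone.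

**26 to 24 and 10 (key disconnection).** The C8a–O1 and C4a–C4 bonds are cut together. The forward reaction generates aryne 25 from silyl triflate 24 and lets it insert into the C–O bond of propiolic acid 10. The cut is made here because it delivers the pyranone oxygen and carbonyl in one operation to two adjacent carbons. The regiochemistry is dictated by the C5 oxygen. The phenol para to the cyclohexenyl carbon is consumed as the triflate leaving group, so no C6 versus C8 choice remains.

**24 to 23, then to 7 and 22.** The 2'-O-MOM group is removed to give phenol 23, whose free hydroxyl is needed for the cycloaddition. The C3''–C4'' and C5''–C6'' bonds are then cut, giving 2'-hydroxychalcone 7 and aryl diene 22. The forward Diels–Alder reaction must be endo and face-selective, and it sets all three stereocentres in one step from two achiral pieces. The silyl triflate is placed on the diene beforehand, so no organometallic chemistry is needed once the ketone is present.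

**22 back to 11.** The C–Si bond of 22 comes from an O-to-C silyl shift in the ortho-bromophenol 19 after silylation to 20 and bromine–lithium exchange to 21. Diene 18 is assembled by two olefinations of aldehyde 16 through enone 17. The bromine enters aldehyde 15 ortho to the silyloxy group, where both free positions are equivalent. Aldehyde 15 comes from lithiation of silyl ether 13 between its two acetal oxygens (aryllithium 14). Ether 13 derives from phenol 12 and phloroglucinol (11). The symmetry of 11 is broken once, at 12, and every later regiochemical question is settled by symmetry or by the two flanking acetals.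

**7 to 4 and 6.** The enone C=C bond is cut by a Claisen–Schmidt disconnection into ketone 4 and aldehyde 6. Ketone 4 comes from 2,4-dihydroxyacetophenone (1) and prenyl bromide (2) through 3. Aldehyde 6 comes from 2,4-dihydroxybenzaldehyde (5).

**10 to 8 to 6.** The carboxyl carbon is removed to give alkyne 8 (through acetylide 9), and 8 is the one-carbon homologue of aldehyde 6. Aldehyde 6 therefore serves two fragments.

## Alternatives that were turned down

**Alternative 1:** The disconnection opens the prenylated resorcinol ring of the aroyl group at C1'–C2' and C5'–C6'. The precursors are ethynyl ketone A1, in which the C4'' carbonyl bears only a terminal alkyne, and the 2-prenyl bis-silyloxy diene A2.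
- Forward key step: the CH2 terminus of A2 bonds to the alkyne beta-carbon and its ketene acetal carbon to the alpha-carbon. The adduct expels its methoxy group and aromatises to A3, with both aroyl-ring hydroxyls free.
- For it: polarity fixes the regiochemistry, and the prenyl group arrives already between the two oxygens. On this point it is stronger than step 1 of the chosen route, where C-prenylation of 1 is only moderately selective. A3 also needs six acetal cleavages instead of eight.
- Against it: the ring it builds is the one ring that can be bought as 1. A1 must already contain the flavone, the C6–C3'' bond and all three stereocentres, so the hard problems are moved upstream unsolved. The C4''–H of A1 is alpha to an ynone and more prone to epimerisation than in 24. The terminal ynone is an unselective Michael acceptor, and the fully substituted ketene acetal end of A2 is hindered and hydrolytically fragile.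
- Comparison: the chosen strategy spends its ring-forming step on the pyranone, where regiochemistry is really in question, and accepts a modest prenylation on a cheap first step.

**Alternative 2:** The disconnection cuts C5''–C6'' and adds a bond from the ketone carbon to C2'', which leads to the benzylidene cyclobutanol A4.
- Forward key step: the potassium alkoxide of A4 undergoes an anionic oxy-Cope rearrangement. The four-membered ring opens between the carbinol carbon and C2'', the isopropenyl CH2 bonds to the benzylidene carbon, and the aryl ketone appears as its enolate. Protonation at C4'' gives A5.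
- For it: the six-membered ring forms in a strain-driven, stereospecific sigmatropic step with no endo/exo question. In principle this is stronger than the Diels–Alder step of the chosen route, where endo selectivity is a real risk.
- Against it: A4 needs three ring stereocentres, one of them quaternary, and a defined benzylidene geometry, so the stereochemical burden is moved, not removed. C4'' is set only by kinetic protonation. A5 carries a para-silyloxy group and still needs desilylation, ortho-silylation and triflation on a ketone-bearing intermediate before any flavone can be built.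
- Comparison: this alternative competes with steps 7–16 and not with the flavone annulation. The chosen route offers in its place a one-step, convergent cycloaddition of 7 and 22 that brings the aryne precursor in ready-made.

**Alternative 3:** The disconnection cuts ring A at C4a–C5 and traces its oxygens back to carbonyl groups, giving pyranone A6. In A6, C3'' bears a beta-keto ester chain that ends in a 4-pyranon-2-ylmethyl ketone.
- Forward key step: base forms the extended enolate of A6, pyranone C3 attacks the ester carbonyl, C4a–C5 forms, and the new ring tautomerises to the 5,7-diol A7.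
- For it: there is no C6/C8 ambiguity, because the cyclohexenyl group is built into the chain. The 5- and 7-hydroxyls emerge free. It needs neither the eight-step silyl triflate diene nor hot fluoride, and on step count for ring A it is as strong as or stronger than the chosen route.
- Against it: C3'' must first be made as a carbon bearing an sp3 CH with ester and ketone, which is a crowded and epimerisable centre. The cyclisation needs several equivalents of strong base next to the C4''–H. The chain methylene can attack the aroyl ketone in a six-membered aldol closure. The beta-keto ester enolate also deactivates the very ester that must be attacked.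
- Comparison: the chosen strategy forms the same two ring A bonds under weakly basic fluoride conditions. It attaches ring A to C3'' as an intact arene in the cycloaddition and brings in the B-ring unit as the simple acid 10.

Key step: step 17

**Assumption on the chemistry:** the borate of the (R)-ligand in step 15 is taken to leave the Si face of the chalcone alpha-carbon open (priorities aroyl carbon > beta-carbon > H). If the sense of induction is the reverse, the (S)-ligand is used and nothing else changes.

**Remark on the chemistry:** rotation about the C3''–aryl bond in 23–28 is taken to be fast enough that rotamers converge on one flavone.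

## Route

### Chalcone 7 (steps 1–4)

Step 1
Reactants: 1 2,4-dihydroxyacetophenone; 2 1-bromo-3-methylbut-2-ene (prenyl bromide)
Product: 3 1-[2,4-dihydroxy-3-(3-methylbut-2-en-1-yl)phenyl]ethan-1-one
Conditions: KOH (10% aq), 0 °C → rt
Reagents that add atoms: none
Why: C-alkylation of the resorcinol-type phenolate in water (phenolate C-prenylation); the carbon between the two oxygens is the most nucleophilic site and the protic medium disfavours O-alkylation, and 3 should be separable from the 5-prenyl and O-prenyl isomers.

Step 2
Reactants: 3 1-[2,4-dihydroxy-3-(3-methylbut-2-en-1-yl)phenyl]ethan-1-one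
Product: 4 1-[2-hydroxy-4-(methoxymethoxy)-3-(3-methylbut-2-en-1-yl)phenyl]ethan-1-one
Conditions: MOMCl (1.2 equiv), K2CO3, acetone, rt
Reagents that add atoms: chloromethyl methyl ether, COCCl
Why: O-alkylation of the phenoxide (Williamson-type acetal formation); only the 4-hydroxyl reacts because the 2-hydroxyl is held in a hydrogen bond to the acetyl group and is flanked by the prenyl chain.

Step 3
Reactants: 5 2,4-dihydroxybenzaldehyde
Product: 6 2,4-bis(methoxymethoxy)benzaldehyde
Conditions: MOMCl (3 equiv), K2CO3, acetone, reflux
Reagents that add atoms: chloromethyl methyl ether, COCCl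
Why: exhaustive O-alkylation; excess reagent at reflux should also convert the chelated 2-hydroxyl of the aldehyde, whose hydrogen bond is weaker than that of the ketone in step 2.

Step 4
Reactants: 4 1-[2-hydroxy-4-(methoxymethoxy)-3-(3-methylbut-2-en-1-yl)phenyl]ethan-1-one; 6 2,4-bis(methoxymethoxy)benzaldehyde
Product: 7 (E)-3-[2,4-bis(methoxymethoxy)phenyl]-1-[2-hydroxy-4-(methoxymethoxy)-3-(3-methylbut-2-en-1-yl)phenyl]prop-2-en-1-one
Conditions: KOH, EtOH/H2O, rt
Reagents that add atoms: none
Why: Claisen–Schmidt condensation; elimination from the aldol gives the conjugated E-enone, the acetals are stable to base, and the 2'-hydroxyl stays free for the boron chelate of step 15.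

### Propiolic acid 10 (steps 5–6)

Step 5
Reactants: 6 2,4-bis(methoxymethoxy)benzaldehyde
Product: 8 1-ethynyl-2,4-bis(methoxymethoxy)benzene
Conditions: dimethyl (1-diazo-2-oxopropyl)phosphonate, K2CO3, MeOH, rt
Reagents that add atoms: dimethyl (1-diazo-2-oxopropyl)phosphonate, COP(=O)(OC)C(=[N+]=[N-])C(C)=O
Why: Seyferth–Gilbert homologation in its Ohira–Bestmann form; the mild carbonate/methanol medium converts the aldehyde into the terminal alkyne without touching the acetals.

Step 6
Reactants: 8 1-ethynyl-2,4-bis(methoxymethoxy)benzene
Product: 10 3-[2,4-bis(methoxymethoxy)phenyl]prop-2-ynoic acid, via lithium acetylide 9 (not isolated)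
Conditions: n-BuLi (1.05 equiv), THF, −78 °C; CO2; cold 0.5 M HCl to pH 3
Reagents that add atoms: carbon dioxide, O=C=O
Why: deprotonation of the terminal alkyne and carboxylation of the acetylide; one equivalent of base at −78 °C avoids ring lithiation next to the acetals, and a cold, brief acidification spares them.

### Diene 22 (steps 7–14)

Step 7
Reactants: 11 phloroglucinol
Product: 12 3,5-bis(methoxymethoxy)phenol
Conditions: MOMCl (2.0 equiv), i-Pr2NEt, DMF, 0 °C → rt
Reagents that add atoms: chloromethyl methyl ether, COCCl
Why: statistical double O-alkylation of a symmetric triol; 12 should be separable from the mono- and tri-ethers, and this is the only place where the symmetry of ring A has to be broken without a directing element.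

Step 8
Reactants: 12 3,5-bis(methoxymethoxy)phenol
Product: 13 [3,5-bis(methoxymethoxy)phenoxy]tri(propan-2-yl)silane
Conditions: i-Pr3SiCl, imidazole, DMF, rt
Reagents that add atoms: chlorotriisopropylsilane, CC(C)[Si](Cl)(C(C)C)C(C)C
Why: O-silylation; the bulky silyl ether does not direct metalation and survives butyllithium and ylides, which the next four steps require.

Step 9
Reactants: 13 [3,5-bis(methoxymethoxy)phenoxy]tri(propan-2-yl)silane
Product: 15 2,6-bis(methoxymethoxy)-4-[tri(propan-2-yl)silyloxy]benzaldehyde, via aryllithium 14 (not isolated)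
Conditions: n-BuLi, THF, 0 °C; DMF, 0 °C → rt; H2O
Reagents that add atoms: N,N-dimethylformamide, CN(C)C=O
Why: directed ortho-metalation between the two chelating acetal oxygens, then formylation; the position between the acetals is doubly activated while the positions next to the silyl ether are shielded.

Step 10
Reactants: 15 2,6-bis(methoxymethoxy)-4-[tri(propan-2-yl)silyloxy]benzaldehyde
Product: 16 3-bromo-2,6-bis(methoxymethoxy)-4-[tri(propan-2-yl)silyloxy]benzaldehyde
Conditions: NBS (1.0 equiv), MeCN, 0 °C
Reagents that add atoms: N-bromosuccinimide, O=C1CCC(=O)N1Br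
Why: electrophilic aromatic bromination; the two free ring positions are equivalent and each lies ortho or para to all three oxygens, and the first bromine deactivates and crowds the ring against a second.

Step 11
Reactants: 16 3-bromo-2,6-bis(methoxymethoxy)-4-[tri(propan-2-yl)silyloxy]benzaldehyde
Product: 17 (E)-4-{3-bromo-2,6-bis(methoxymethoxy)-4-[tri(propan-2-yl)silyloxy]phenyl}but-3-en-2-one
Conditions: Ph3P=CHC(O)CH3, toluene, 110 °C
Reagents that add atoms: (acetylmethylene)triphenylphosphorane, CC(=O)C=P(c1ccccc1)(c1ccccc1)c1ccccc1
Why: Wittig reaction of a stabilised ylide, E-selective under neutral conditions that leave the aryl silyl ether and the acetals alone; the hindered aldehyde should need the reflux temperature.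

Step 12
Reactants: 17 (E)-4-{3-bromo-2,6-bis(methoxymethoxy)-4-[tri(propan-2-yl)silyloxy]phenyl}but-3-en-2-one
Product: 18 {2-bromo-3,5-bis(methoxymethoxy)-4-[(1E)-3-methylbuta-1,3-dien-1-yl]phenoxy}tri(propan-2-yl)silane
Conditions: Ph3PCH3Br, NaN(SiMe3)2, THF, 0 °C → rt
Reagents that add atoms: methyltriphenylphosphonium bromide, C[P+](c1ccccc1)(c1ccccc1)c1ccccc1.[Br-]
Why: Wittig methylenation of the methyl ketone; 1,2-addition of the non-stabilised ylide gives the 2-substituted diene with the E-styrenyl geometry of 17 unchanged.

Step 13
Reactants: 18 {2-bromo-3,5-bis(methoxymethoxy)-4-[(1E)-3-methylbuta-1,3-dien-1-yl]phenoxy}tri(propan-2-yl)silane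
Product: 19 2-bromo-3,5-bis(methoxymethoxy)-4-[(1E)-3-methylbuta-1,3-dien-1-yl]phenol
Conditions: Bu4NF, THF, 0 °C; H2O
Reagents that add atoms: none
Why: fluoride cleavage of the aryl silyl ether; nothing else in 18 reacts with fluoride.

Step 14
Reactants: 19 2-bromo-3,5-bis(methoxymethoxy)-4-[(1E)-3-methylbuta-1,3-dien-1-yl]phenol
Product: 22 3,5-bis(methoxymethoxy)-4-[(1E)-3-methylbuta-1,3-dien-1-yl]-2-(trimethylsilyl)phenyl trifluoromethanesulfonate, via trimethylsilyl ether 20 (not isolated), via lithium phenolate 21 (not isolated)
Conditions: (Me3Si)2NH, THF, 65 °C, then evaporation; n-BuLi (1.05 equiv), THF, −78 °C; PhNTf2, −78 °C → rt; H2O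
Reagents that add atoms: hexamethyldisilazane, C[Si](C)(C)N[Si](C)(C)C; N-phenylbis(trifluoromethanesulfonimide), O=S(=O)(N(c1ccccc1)S(=O)(=O)C(F)(F)F)C(F)(F)F
Why: O-silylation, bromine–lithium exchange and retro-Brook 1,3-shift of silicon from oxygen to carbon, then O-triflation of the phenolate; exchange at −78 °C should be much faster than addition of butyllithium to the aryl diene, and the mild triflating agent spares diene and acetals.

### Union and flavone annulation (steps 15–19)

Step 15
Reactants: 7 (E)-3-[2,4-bis(methoxymethoxy)phenyl]-1-[2-hydroxy-4-(methoxymethoxy)-3-(3-methylbut-2-en-1-yl)phenyl]prop-2-en-1-one; 22 3,5-bis(methoxymethoxy)-4-[(1E)-3-methylbuta-1,3-dien-1-yl]-2-(trimethylsilyl)phenyl trifluoromethanesulfonate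
Product: 23 (3''S,4''R,5''S)-3''-[2,6-bis(methoxymethoxy)-4-(trifluoromethanesulfonyloxy)-3-(trimethylsilyl)phenyl]-4''-[2-hydroxy-4-(methoxymethoxy)-3-(3-methylbut-2-en-1-yl)benzoyl]-5''-[2,4-bis(methoxymethoxy)phenyl]-1''-methylcyclohex-1''-ene
Conditions: (R)-3,3'-diphenyl-2,2'-binaphthalene-1,1'-diol (1.2 equiv), BH3·THF (1.2 equiv), AcOH (1.2 equiv), THF, rt; then 7; then 22 (1.5 equiv), PhCF3, rt → 40 °C
Reagents that add atoms: none
Why: Diels–Alder cycloaddition of a 2'-hydroxychalcone activated as a chiral boron chelate of its hydroxy ketone; the diene CH2 bonds to the beta-carbon and the aryl-bearing terminus to the alpha-carbon, the endo transition state puts the C3'' aryl cis to the aroyl group and the E-alkene keeps aroyl and C5'' aryl trans. The ligand shields the Re face of the alpha-carbon, so the triad should arise as (3''S,4''R,5''S); any exo isomer differs at C3'' and should be separable.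

Step 16
Reactants: 23 the endo adduct with free 2'-hydroxyl
Product: 24 (3''S,4''R,5''S)-3''-[2,6-bis(methoxymethoxy)-4-(trifluoromethanesulfonyloxy)-3-(trimethylsilyl)phenyl]-4''-[2,4-bis(methoxymethoxy)-3-(3-methylbut-2-en-1-yl)benzoyl]-5''-[2,4-bis(methoxymethoxy)phenyl]-1''-methylcyclohex-1''-ene
Conditions: KN(SiMe3)2 (1.05 equiv), THF, −78 °C; MOMCl, −78 → 0 °C
Reagents that add atoms: chloromethyl methyl ether, COCCl
Why: O-alkylation of the chelated phenoxide; one equivalent of a soluble base at −78 °C removes the phenolic proton long before the hindered C4''–H, and the absence of fluoride leaves the silyl triflate intact.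

Step 17
Reactants: 24 the silyl triflate ketone; 10 3-[2,4-bis(methoxymethoxy)phenyl]prop-2-ynoic acid
Product: 26 (3''S,4''R,5''S)-3''-{3-[3-(2,4-bis(methoxymethoxy)phenyl)prop-2-ynoyl]-4-hydroxy-2,6-bis(methoxymethoxy)phenyl}-4''-[2,4-bis(methoxymethoxy)-3-(3-methylbut-2-en-1-yl)benzoyl]-5''-[2,4-bis(methoxymethoxy)phenyl]-1''-methylcyclohex-1''-ene, via aryne 25 (not isolated)
Conditions: CsF (4 equiv), 10 (1.5 equiv), THF, sealed tube, 125 °C
Reagents that add atoms: none
Why: Fluoride attacks the silicon of 24 and triflate leaves, giving aryne 25 with its strained bond between C4a and C8a. The C5 acetal oxygen polarises and distorts the aryne so that the carboxylate of 10 adds at C8a, the carbon remote from it, which places the aryl anion on C4a beside the stabilising oxygen. That anion adds to the neighbouring ester carbonyl through a four-membered alkoxide, which opens to the chelated phenoxide of 26; the aryne has thus inserted into the C–O bond of the acid, and O1 comes from the acid, not from the triflate. The closest known reaction type is the fluoride-induced insertion of arynes into the C–O bond of carboxylic acids to give ortho-hydroxyaryl ketones, known also for 3-alkoxyarynes and for arylpropiolic acids. No ring is closed and no stereocentre is formed. The step needs regioselectivity, secured by the C5 oxygen as the only substituent next to the aryne. It needs acyl migration ahead of protonation of the aryl anion, secured by hot aprotic THF and excess CsF with no proton source beyond the acid itself. It needs chemoselectivity for the carboxylate over fluoride, the alkenes and the C4''–H, secured by the excess of 10 and the hindered, twisted ketone. If the phenoxide of 26 begins to close to 28 in the hot flask, nothing is lost, because step 18 takes both to 28.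

Step 18
Reactants: 26 the ortho-hydroxyaryl ynone
Product: 28 (3''S,4''R,5''S)-3''-{2-[2,4-bis(methoxymethoxy)phenyl]-5,7-bis(methoxymethoxy)-4-oxo-4H-chromen-6-yl}-4''-[2,4-bis(methoxymethoxy)-3-(3-methylbut-2-en-1-yl)benzoyl]-5''-[2,4-bis(methoxymethoxy)phenyl]-1''-methylcyclohex-1''-ene, via enaminone 27 (not isolated)
Conditions: Et2NH (5 equiv), EtOH/THF, 50 °C
Reagents that add atoms: none
Why: amine-mediated 6-endo oxa-Michael cyclisation; diethylamine adds to the ynone to give the beta-aminoenone, the C8a phenol then displaces the amine at the beta-carbon, which closes only the six-membered ring, and the single free phenol allows only one flavone.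

Step 19
Reactants: 28 the octa-MOM flavone
Product: 29 CNP0270206.1, (3''S,4''R,5''S)-3''-[2-(2,4-dihydroxyphenyl)-5,7-dihydroxy-4-oxo-4H-chromen-6-yl]-4''-[2,4-dihydroxy-3-(3-methylbut-2-en-1-yl)benzoyl]-5''-(2,4-dihydroxyphenyl)-1''-methylcyclohex-1''-ene
Conditions: HCl (3 M aq)/MeOH/THF, 40 °C
Reagents that add atoms: none
Why: acid-catalysed acetal exchange with methanol removes all eight MOM groups; the temperature is kept low and the time short so that the prenyl group and the ketone do not react with the liberated phenols, and no stereocentre is touched.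

## Compound list

1 | 2,4-dihydroxyacetophenone | CC(=O)c1ccc(O)cc1O | starting material
2 | 1-bromo-3-methylbut-2-ene | CC(C)=CCBr | starting material
3 | 1-[2,4-dihydroxy-3-(3-methylbut-2-en-1-yl)phenyl]ethan-1-one | CC(=O)c1ccc(O)c(CC=C(C)C)c1O | intermediate
4 | 1-[2-hydroxy-4-(methoxymethoxy)-3-(3-methylbut-2-en-1-yl)phenyl]ethan-1-one | CC(=O)c1ccc(OCOC)c(CC=C(C)C)c1O | intermediate
5 | 2,4-dihydroxybenzaldehyde | O=Cc1ccc(O)cc1O | starting material
6 | 2,4-bis(methoxymethoxy)benzaldehyde | O=Cc1ccc(OCOC)cc1OCOC | intermediate
7 | (E)-3-[2,4-bis(methoxymethoxy)phenyl]-1-[2-hydroxy-4-(methoxymethoxy)-3-(3-methylbut-2-en-1-yl)phenyl]prop-2-en-1-one | CC(C)=CCc1c(OCOC)ccc(C(=O)/C=C/c2ccc(OCOC)cc2OCOC)c1O | intermediate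
8 | 1-ethynyl-2,4-bis(methoxymethoxy)benzene | C#Cc1ccc(OCOC)cc1OCOC | intermediate
9 | lithium [2,4-bis(methoxymethoxy)phenyl]acetylide | [Li]C#Cc1ccc(OCOC)cc1OCOC | intermediate
10 | 3-[2,4-bis(methoxymethoxy)phenyl]prop-2-ynoic acid | OC(=O)C#Cc1ccc(OCOC)cc1OCOC | intermediate
11 | phloroglucinol | Oc1cc(O)cc(O)c1 | starting material
12 | 3,5-bis(methoxymethoxy)phenol | COCOc1cc(O)cc(OCOC)c1 | intermediate
13 | [3,5-bis(methoxymethoxy)phenoxy]tri(propan-2-yl)silane | COCOc1cc(OCOC)cc(O[Si](C(C)C)(C(C)C)C(C)C)c1 | intermediate
14 | 2,6-bis(methoxymethoxy)-4-[tri(propan-2-yl)silyloxy]phenyllithium | [Li]c1c(OCOC)cc(O[Si](C(C)C)(C(C)C)C(C)C)cc1OCOC | intermediate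
15 | 2,6-bis(methoxymethoxy)-4-[tri(propan-2-yl)silyloxy]benzaldehyde | O=Cc1c(OCOC)cc(O[Si](C(C)C)(C(C)C)C(C)C)cc1OCOC | intermediate
16 | 3-bromo-2,6-bis(methoxymethoxy)-4-[tri(propan-2-yl)silyloxy]benzaldehyde | O=Cc1c(OCOC)c(Br)c(O[Si](C(C)C)(C(C)C)C(C)C)cc1OCOC | intermediate
17 | (E)-4-{3-bromo-2,6-bis(methoxymethoxy)-4-[tri(propan-2-yl)silyloxy]phenyl}but-3-en-2-one | CC(=O)/C=C/c1c(OCOC)c(Br)c(O[Si](C(C)C)(C(C)C)C(C)C)cc1OCOC | intermediate
18 | {2-bromo-3,5-bis(methoxymethoxy)-4-[(1E)-3-methylbuta-1,3-dien-1-yl]phenoxy}tri(propan-2-yl)silane | CC(=C)/C=C/c1c(OCOC)c(Br)c(O[Si](C(C)C)(C(C)C)C(C)C)cc1OCOC | intermediate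
19 | 2-bromo-3,5-bis(methoxymethoxy)-4-[(1E)-3-methylbuta-1,3-dien-1-yl]phenol | CC(=C)/C=C/c1c(OCOC)c(Br)c(O)cc1OCOC | intermediate
20 | {2-bromo-3,5-bis(methoxymethoxy)-4-[(1E)-3-methylbuta-1,3-dien-1-yl]phenoxy}trimethylsilane | CC(=C)/C=C/c1c(OCOC)c(Br)c(O[Si](C)(C)C)cc1OCOC | intermediate
21 | lithium 3,5-bis(methoxymethoxy)-4-[(1E)-3-methylbuta-1,3-dien-1-yl]-2-(trimethylsilyl)phenolate | [Li+].CC(=C)/C=C/c1c(OCOC)c([Si](C)(C)C)c([O-])cc1OCOC | intermediate
22 | 3,5-bis(methoxymethoxy)-4-[(1E)-3-methylbuta-1,3-dien-1-yl]-2-(trimethylsilyl)phenyl trifluoromethanesulfonate | CC(=C)/C=C/c1c(OCOC)c([Si](C)(C)C)c(OS(=O)(=O)C(F)(F)F)cc1OCOC | intermediate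
23 | endo cycloadduct with free 2'-hydroxyl, (3''S,4''R,5''S), name as in step 15 | CC(C)=CCc1c(OCOC)ccc(C(=O)[C@H]2[C@@H](c3c(OCOC)cc(OS(=O)(=O)C(F)(F)F)c([Si](C)(C)C)c3OCOC)C=C(C)C[C@@H]2c2ccc(OCOC)cc2OCOC)c1O | intermediate
24 | fully MOM-protected silyl triflate ketone, (3''S,4''R,5''S), name as in step 16 | CC(C)=CCc1c(OCOC)ccc(C(=O)[C@H]2[C@@H](c3c(OCOC)cc(OS(=O)(=O)C(F)(F)F)c([Si](C)(C)C)c3OCOC)C=C(C)C[C@@H]2c2ccc(OCOC)cc2OCOC)c1OCOC | intermediate
25 | aryne from 24: the 3,4-didehydro-2,6-bis(methoxymethoxy)phenyl group at C3'' (strained bond between flavone C4a and C8a), other groups as in 24 | CC(C)=CCc1c(OCOC)ccc(C(=O)[C@H]2[C@@H](C3=C(OCOC)C#CC=C3OCOC)C=C(C)C[C@@H]2c2ccc(OCOC)cc2OCOC)c1OCOC | intermediate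
26 | ortho-hydroxyaryl ynone, (3''S,4''R,5''S), name as in step 17 | CC(C)=CCc1c(OCOC)ccc(C(=O)[C@H]2[C@@H](c3c(OCOC)cc(O)c(C(=O)C#Cc5ccc(OCOC)cc5OCOC)c3OCOC)C=C(C)C[C@@H]2c2ccc(OCOC)cc2OCOC)c1OCOC | intermediate
27 | beta-(diethylamino)enone from 26 (alkene geometry not defined), other groups as in 26 | CC(C)=CCc1c(OCOC)ccc(C(=O)[C@H]2[C@@H](c3c(OCOC)cc(O)c(C(=O)C=C(N(CC)CC)c5ccc(OCOC)cc5OCOC)c3OCOC)C=C(C)C[C@@H]2c2ccc(OCOC)cc2OCOC)c1OCOC | intermediate
28 | octa-MOM flavone, (3''S,4''R,5''S), name as in step 18 | CC(C)=CCc1c(OCOC)ccc(C(=O)[C@H]2[C@@H](c3c(OCOC)cc4oc(-c5ccc(OCOC)cc5OCOC)cc(=O)c4c3OCOC)C=C(C)C[C@@H]2c2ccc(OCOC)cc2OCOC)c1OCOC | intermediate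
29 | CNP0270206.1, (3''S,4''R,5''S), name as in step 19 | CC(C)=CCc1c(O)ccc(C(=O)[C@H]2[C@@H](c3c(O)cc4oc(-c5ccc(O)cc5O)cc(=O)c4c3O)C=C(C)C[C@@H]2c2ccc(O)cc2O)c1O | target

## Step count and least certain steps

Total: 19 steps. Longest linear sequence: 13 steps (steps 7–19, from phloroglucinol 11).

**Step 17 (key step).** The aryl anion on C4a may be protonated before the acyl group migrates, which would leave a simple aryl ester. Fluoride and carboxylate at 125 °C may also epimerise C4'', the propiolate may decarboxylate, or the phenoxide product may close in the 5-exo sense. The fallback keeps the aryne but replaces the acyl shift by a cycloaddition that does not compete with protonation. It sets out from 24: CsF in DMF at rt to 50 °C followed by water should give, through formal insertion of the aryne into the formamide C=O bond and hydrolysis, the salicylaldehyde F1, with the oxygen again on C8a. Addition of lithium acetylide 9 (2.2 equiv, THF, −78 °C) to the aldehyde should give the propargylic alcohol F2, and MnO2 in CH2Cl2 should oxidise it to the ynone. The fallback comes back to the route at 26.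

**Step 15.** The cycloaddition may give poor endo/exo selectivity or poor facial selectivity, or the twisted, triflate-bearing aryl diene may react slowly. The fallback gives up asymmetric induction for resolution. It sets out from 7 and 22: silica-supported zerovalent silver nanoparticles (CH2Cl2, 50 °C), which favour the endo mode with 2'-hydroxychalcones, should give the racemic endo adduct F3. Chromatography on a chiral stationary phase then separates the enantiomers, and the fallback comes back at 23.

**Step 14.** Butyllithium may add to the aryl diene or start its oligomerisation before bromine–lithium exchange and silyl migration are complete. The fallback forms the C–Si bond without any organolithium and before the diene exists. It sets out from 16: silylation catalysed by zerovalent palladium (Pd2(dba)3, that is tris(dibenzylideneacetone)dipalladium, with 2-(di-tert-butylphosphino)biphenyl, Me3SiSiMe3, LiOAc, DMF, 100 °C) should give the 3-(trimethylsilyl) aldehyde F4. The two Wittig reactions of steps 11 and 12 then lead through enone F5 to diene F6, Bu4NF frees the ortho-silyl phenol F7, and PhNTf2 with K2CO3 in THF triflates it. The fallback comes back at 22.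

**Step 19.** Acid may add a liberated phenol across the prenyl alkene to form a chroman, ketalise the ketone with flanking phenols, or leave some acetals in place if the conditions are kept mild enough to avoid these. The fallback changes the cleavage mechanism from protic solvolysis to Lewis-acid activation with thiol capture. It sets out from 28: ZnBr2 and propane-1-thiol in CH2Cl2 at 0 °C for minutes, where the methoxymethyl groups leave as a thioacetal and no strong protic acid is present. It comes back at 29 with no new intermediate.

**Step 1.** Prenylation may go to C5, to oxygen or twice, which lowers the supply of 3. The fallback fixes the position by a halogen. It sets out from 1: iodination with I2/HIO3 in aqueous EtOH at the carbon between the hydroxyls should give 1-(2,4-dihydroxy-3-iodophenyl)ethan-1-one F8. MOMCl/K2CO3 as in step 2 gives the 4-O-MOM iodide F9, and Stille coupling with tributyl(3-methylbut-2-en-1-yl)stannane (Pd(PPh3)4, DMF, 90 °C) installs the prenyl group. The fallback comes back at 4.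

## Further compounds

F1 | step 17 | salicylaldehyde: compound 24 with OH on C8a and CHO on C4a in place of triflate and silyl group | CC(C)=CCc1c(OCOC)ccc(C(=O)[C@H]2[C@@H](c3c(OCOC)cc(O)c(C=O)c3OCOC)C=C(C)C[C@@H]2c2ccc(OCOC)cc2OCOC)c1OCOC
F2 | step 17 | propargylic alcohol from F1 and 9 (carbinol configuration not defined) | CC(C)=CCc1c(OCOC)ccc(C(=O)[C@H]2[C@@H](c3c(OCOC)cc(O)c(C(O)C#Cc5ccc(OCOC)cc5OCOC)c3OCOC)C=C(C)C[C@@H]2c2ccc(OCOC)cc2OCOC)c1OCOC
F3 | step 15 | racemic endo adduct (23 and its mirror image, 1:1) | CC(C)=CCc1c(OCOC)ccc(C(=O)[C@H]2[C@@H](c3c(OCOC)cc(OS(=O)(=O)C(F)(F)F)c([Si](C)(C)C)c3OCOC)C=C(C)C[C@@H]2c2ccc(OCOC)cc2OCOC)c1O.CC(C)=CCc1c(OCOC)ccc(C(=O)[C@@H]2[C@H](c3c(OCOC)cc(OS(=O)(=O)C(F)(F)F)c([Si](C)(C)C)c3OCOC)C=C(C)C[C@H]2c2ccc(OCOC)cc2OCOC)c1O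
F4 | step 14 | 2,6-bis(methoxymethoxy)-4-[tri(propan-2-yl)silyloxy]-3-(trimethylsilyl)benzaldehyde | O=Cc1c(OCOC)c([Si](C)(C)C)c(O[Si](C(C)C)(C(C)C)C(C)C)cc1OCOC
F5 | step 14 | (E)-4-{2,6-bis(methoxymethoxy)-4-[tri(propan-2-yl)silyloxy]-3-(trimethylsilyl)phenyl}but-3-en-2-one | CC(=O)/C=C/c1c(OCOC)c([Si](C)(C)C)c(O[Si](C(C)C)(C(C)C)C(C)C)cc1OCOC
F6 | step 14 | {3,5-bis(methoxymethoxy)-4-[(1E)-3-methylbuta-1,3-dien-1-yl]-2-(trimethylsilyl)phenoxy}tri(propan-2-yl)silane | CC(=C)/C=C/c1c(OCOC)c([Si](C)(C)C)c(O[Si](C(C)C)(C(C)C)C(C)C)cc1OCOC
F7 | step 14 | 3,5-bis(methoxymethoxy)-4-[(1E)-3-methylbuta-1,3-dien-1-yl]-2-(trimethylsilyl)phenol | CC(=C)/C=C/c1c(OCOC)c([Si](C)(C)C)c(O)cc1OCOC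
F0 | step 19 | none | none
F8 | step 1 | 1-(2,4-dihydroxy-3-iodophenyl)ethan-1-one | CC(=O)c1ccc(O)c(I)c1O
F9 | step 1 | 1-[2-hydroxy-3-iodo-4-(methoxymethoxy)phenyl]ethan-1-one | CC(=O)c1ccc(OCOC)c(I)c1O
A1 | alternative 1 | ethynyl ketone: the C4'' carbonyl bears a terminal alkyne, flavone and C5'' aryl as in 28 | C#CC(=O)[C@H]2[C@@H](c3c(OCOC)cc4oc(-c5ccc(OCOC)cc5OCOC)cc(=O)c4c3OCOC)C=C(C)C[C@@H]2c2ccc(OCOC)cc2OCOC
A2 | alternative 1 | 1-methoxy-2-(3-methylbut-2-en-1-yl)-1,3-bis(trimethylsilyloxy)buta-1,3-diene (ketene acetal geometry not defined) | COC(O[Si](C)(C)C)=C(CC=C(C)C)C(=C)O[Si](C)(C)C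
A3 | alternative 1 | target with free aroyl-ring hydroxyls and six MOM ethers | CC(C)=CCc1c(O)ccc(C(=O)[C@H]2[C@@H](c3c(OCOC)cc4oc(-c5ccc(OCOC)cc5OCOC)cc(=O)c4c3OCOC)C=C(C)C[C@@H]2c2ccc(OCOC)cc2OCOC)c1O
A4 | alternative 2 | 1,3-diaryl-2-benzylidene-4-isopropenylcyclobutanol (only the aryl-bearing ring CH is assigned; carbinol carbon, isopropenyl-bearing carbon and benzylidene geometry are those the rearrangement demands) | CC(C)=CCc1c(OCOC)ccc(C2(O)C(=Cc3ccc(OCOC)cc3OCOC)[C@@H](c3c(OCOC)cc(O[Si](C(C)C)(C(C)C)C(C)C)cc3OCOC)C2C(C)=C)c1OCOC
A5 | alternative 2 | protected cyclohexenyl aryl ketone with a 4-silyloxy-2,6-bis(methoxymethoxy)phenyl group at C3'' | CC(C)=CCc1c(OCOC)ccc(C(=O)[C@H]2[C@@H](c3c(OCOC)cc(O[Si](C(C)C)(C(C)C)C(C)C)cc3OCOC)C=C(C)C[C@@H]2c2ccc(OCOC)cc2OCOC)c1OCOC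
A6 | alternative 3 | methyl beta-keto ester on C3'' ending in a [6-aryl-4-oxo-4H-pyran-2-yl]methyl ketone (ester-bearing CH not defined) | CC(C)=CCc1c(OCOC)ccc(C(=O)[C@H]2[C@@H](C(C(=O)OC)C(=O)Cc3cc(=O)cc(-c4ccc(OCOC)cc4OCOC)o3)C=C(C)C[C@@H]2c2ccc(OCOC)cc2OCOC)c1OCOC
A7 | alternative 3 | target with free 5- and 7-hydroxyls and six MOM ethers | CC(C)=CCc1c(OCOC)ccc(C(=O)[C@H]2[C@@H](c3c(O)cc4oc(-c5ccc(OCOC)cc5OCOC)cc(=O)c4c3O)C=C(C)C[C@@H]2c2ccc(OCOC)cc2OCOC)c1OCOC
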